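The cyclopentane (C4–C5–C8–C9–C10) is cut at C4–C5 and C9–C10: C5 is β to the C7 ring ketone and C10 is a carbinol β to C8, a Michael/aldol retron. In the key step a silylium catalyst turns an acyclic 2-silyloxydienyl ketone (C9=C8–C5=C6–C7=O) into a vinylogous oxyallyl cation that is captured by the tethered (Z)-enol silane C4=C10. Both rings close at once and C4, C5 and C10 are set from C3. The precursor is assembled from a (Z)-vinyl iodide and a dienyl Weinreb amide.

Key step: step 8

Remarks on the chemistry:
- Atom labels (not IUPAC): seven-membered ring C1(Me)=C2–C3(O-aroyl)–C4(H)–C5(Me)–C6H2–C7(=O); five-membered ring C4–C5–C8(OH)–C9H2–C10(OH)(iPr). β is the face of the C5 methyl group. The target is 3α-aroyloxy, 4α-H, 5β-Me, 8β-OH, 10β-OH, 10α-iPr (3S,4S,5R,8R,10R in these labels).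
- TBS = tert-butyldimethylsilyl; Ipc = isopinocampheyl; Tf = trifluoromethanesulfonyl.
- Assumption: (−)-Ipc2BCl is taken to give the (R)-aldol 7. If the sense of induction proves opposite, (+)-Ipc2BCl is used and nothing else changes.

Step 1
Reactants: 1 but-2-yn-1-ol
Product: 3 (Z)-3-iodobut-2-en-1-ol, via alkenylaluminate 2 (not isolated)
Conditions: Red-Al, THF, 0 °C → rt; then I2, THF, −78 → 0 °C
Reagents that add atoms: iodine, II
Why: Hydroxyl-directed trans-hydroalumination of the propargylic alcohol should give the cyclic alkenylaluminate with aluminium on C3, and iodinolysis with retention fixes the (Z)-geometry (iodine cis to the CH2OH carbon).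

Step 2
Reactants: 3 (Z)-3-iodobut-2-en-1-ol
Product: 4 (Z)-3-iodobut-2-enal
Conditions: activated MnO2, CH2Cl2, rt, dark
Reagents that add atoms: none
Why: Allylic alcohol oxidation with MnO2 is neutral and selective, so the (Z)-β-iodo enal should form without isomerisation and is used at once.

Step 3
Reactants: 4 (Z)-3-iodobut-2-enal; 5 3-methylbutan-2-one
Product: 7 (R,Z)-5-hydroxy-7-iodo-2-methyloct-6-en-3-one, via boron enolate 6 (not isolated)
Conditions: (−)-Ipc2BCl, Et3N, Et2O, 0 °C; then 4, −78 → −20 °C; H2O2, MeOH, pH 7 buffer, 0 °C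
Reagents that add atoms: none
Why: Paterson boron aldol reaction: Ipc2BCl/Et3N enolises the methyl ketone only at the methyl group, and the isopinocampheyl ligands control the aldehyde face in the cyclic transition state, which sets C3.

Step 4
Reactants: 7 (R,Z)-5-hydroxy-7-iodo-2-methyloct-6-en-3-one
Product: 8 (3Z,5R,6Z)-3,5-bis[(tert-butyldimethylsilyl)oxy]-7-iodo-2-methylocta-3,6-diene
Conditions: TBSOTf (2.5 equiv), Et3N, CH2Cl2, −78 → 0 °C
Reagents that add atoms: tert-butyldimethylsilyl trifluoromethanesulfonate, CC(C)(C)[Si](C)(C)OS(=O)(=O)C(F)(F)F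
Why: Soft enolisation (silyl triflate/amine) silylates the alcohol and should convert the ketone into the enol silane on the less hindered, inductively activated CH2 side with the (Z)-geometry (silyloxy cis to C3), which avoids the isopropyl/C3 clash.

Step 5
Reactants: 9 butane-2,3-dione (3 equiv); 10 N-methoxy-N-methyl-2-(triphenyl-λ5-phosphanylidene)acetamide
Product: 11 (2E)-N-methoxy-N,3-dimethyl-4-oxopent-2-enamide
Conditions: CH2Cl2, rt → 40 °C
Reagents that add atoms: none
Why: Wittig olefination of the activated 1,2-diketone by a stabilised ylide should give the (E)-alkene (amide carbonyl trans to acetyl), and the excess of dione suppresses double olefination.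

Step 6
Reactants: 11 (2E)-N-methoxy-N,3-dimethyl-4-oxopent-2-enamide
Product: 12 (2E)-4-[(tert-butyldimethylsilyl)oxy]-N-methoxy-N,3-dimethylpenta-2,4-dienamide
Conditions: TBSOTf (1.2 equiv), Et3N, CH2Cl2, −78 → 0 °C
Reagents that add atoms: tert-butyldimethylsilyl trifluoromethanesulfonate, CC(C)(C)[Si](C)(C)OS(=O)(=O)C(F)(F)F
Why: Silyl enol ether formation from a methyl ketone whose only α-hydrogens are on the methyl group should give the 2-silyloxydiene.

Step 7
Reactants: 8 (3Z,5R,6Z)-3,5-bis[(tert-butyldimethylsilyl)oxy]-7-iodo-2-methylocta-3,6-diene; 12 (2E)-4-[(tert-butyldimethylsilyl)oxy]-N-methoxy-N,3-dimethylpenta-2,4-dienamide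
Product: 14 (3Z,5S,6Z,9E)-3,5,11-tris[(tert-butyldimethylsilyl)oxy]-2,7,10-trimethyldodeca-3,6,9,11-tetraen-8-one, via alkenyllithium 13 (not isolated)
Conditions: t-BuLi (2.1 equiv), Et2O, −78 °C; then 12, THF, −78 → −40 °C; aq. NH4Cl
Reagents that add atoms: none
Why: Iodine–lithium exchange with retention of the (Z)-geometry followed by Weinreb ketone synthesis; the chelated tetrahedral adduct prevents over-addition and the β,β-disubstituted enamide favours 1,2-attack.

Step 8
Reactants: 14 (3Z,5S,6Z,9E)-3,5,11-tris[(tert-butyldimethylsilyl)oxy]-2,7,10-trimethyldodeca-3,6,9,11-tetraen-8-one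
Product: 15 tris-silyl bicyclic ketone (trans-fused 5/7 bicycle; C1(Me)=C2 and C6=C7(OTBS) dienol ether, C8 ketone, 3α-OTBS, 4α-H, 5β-Me, 10β-OTBS, 10α-iPr)
Conditions: Tf2NH (5 mol %), CH2Cl2 (5 mM), −78 → −40 °C; Et3N quench
Reagents that add atoms: none
Why: Proposed new method: TBSNTf2 (formed from Tf2NH and an enol silane) binds O7 and turns the 2-silyloxydienyl ketone into a vinylogous oxyallyl cation; C4 of the tethered (Z)-enol silane attacks C5 (7-endo-trig Mukaiyama–Michael, seven-membered ring), the silyloxocarbenium ion at C10 is then captured by C9 of the flanking enol silane (5-exo-trig, enol-endo Mukaiyama aldol, five-membered ring), and the released silylium ion ends on O7 as the dienol ether, so the step is an isomerisation. The closest known types are domino Mukaiyama–Michael/aldol reactions and the (3+2) capture of Nazarov-derived oxyallyl cations by enol silanes. C4 is set by C3: allylic 1,3-strain with the (Z)-silyloxy group holds H3 in the enol-ether plane, so C5 adds to the face that carries the tether, anti to the C3 silyloxy group. C5 follows from the (E)-C5=C6 geometry and a compact transition state with C4=C10 antiperiplanar to C5=C6 and stacked over C8=C9, which should give the trans ring fusion (H4 anti to the C5 methyl). C10 keeps the (Z)-enol-ether geometry because both bonds form on the same face of C4=C10 (silyloxy cis to C3, isopropyl cis to H4). The step needs 1,4- over 1,2-addition and closure before desilylation: with the non-nucleophilic triflimide any 1,2-adduct stays reversible, only the 1,4-adduct has an enol silane in reach to quench the oxocarbenium ion, and the inward C3 and C5-methyl substituents disfavour the planar conformer needed for a Nazarov closure.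

Step 9
Reactants: 15 tris-silyl bicyclic ketone
Product: 17 diol enone (C7 ketone, C1=C2, 3α-OH, 8β-OH, 10β-OTBS; 4α-H, 5β-Me, 10α-iPr), via cyclopentanol 16 (not isolated)
Conditions: NaBH4, MeOH/THF, −40 → 0 °C; then HF·pyridine, pyridine, THF, 0 °C → rt
Reagents that add atoms: none
Why: Ketone reduction by NaBH4 then selective desilylation: the enone is masked as its silyl dienol ether, so only C8 is reduced, from the α-face anti to the angular methyl and the C10 silyloxy group (as in 17-keto steroids), giving the 8β-alcohol; buffered HF·pyridine should then hydrolyse the dienol ether to the enone and cleave the secondary allylic silyl ether while the hindered tertiary one stays.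

Step 10
Reactants: 17 diol enone; 18 4-[(tert-butyldimethylsilyl)oxy]benzoic acid
Product: 19 3α-{4-[(tert-butyldimethylsilyl)oxy]benzoyloxy} ester of 17 (8β-OH free, 10β-OTBS)
Conditions: EDC·HCl, DMAP, CH2Cl2, 0 °C → rt
Reagents that add atoms: none
Why: Steglich esterification should occur at the allylic C3 hydroxyl, because the C8 hydroxyl is neopentylic and flanked on its own face by the angular methyl and the tertiary silyl ether.

Step 11
Reactants: 19 silyl-protected ester
Product: 20 CNP0199397.1 (3α-(4-hydroxybenzoyloxy), 8β,10β-dihydroxy enone)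
Conditions: HF (48 % aq.), MeCN, 0 °C → rt
Reagents that add atoms: none
Why: Acidic fluoride desilylation should remove the aryl and the tertiary silyl ether without touching the ester or the enone.

Compound list
1 | but-2-yn-1-ol | CC#CCO | starting material
2 | sodium 2,2-bis(2-methoxyethoxy)-3-methyl-2,5-dihydro-1,2-oxaluminol-2-uide (cyclic alkenylaluminate) | CC1=CCO[Al-]1(OCCOC)OCCOC.[Na+] | intermediate
3 | (Z)-3-iodobut-2-en-1-ol | C/C(I)=C/CO | intermediate
4 | (Z)-3-iodobut-2-enal | C/C(I)=C/C=O | intermediate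
5 | 3-methylbutan-2-one | CC(C)C(C)=O | starting material
6 | diisopinocampheylboron enolate of 5 (from (−)-Ipc2BCl) | C=C(C(C)C)OB([C@@H]1C[C@@H]2C[C@H]([C@H]1C)C2(C)C)[C@@H]1C[C@@H]2C[C@H]([C@H]1C)C2(C)C | intermediate
7 | (R,Z)-5-hydroxy-7-iodo-2-methyloct-6-en-3-one | CC(C)C(=O)C[C@@H](O)/C=C(C)\I | intermediate
8 | (3Z,5R,6Z)-3,5-bis[(tert-butyldimethylsilyl)oxy]-7-iodo-2-methylocta-3,6-diene | CC(C)/C(O[Si](C)(C)C(C)(C)C)=C/[C@@H](O[Si](C)(C)C(C)(C)C)/C=C(C)\I | intermediate
9 | butane-2,3-dione | CC(=O)C(C)=O | starting material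
10 | N-methoxy-N-methyl-2-(triphenyl-λ5-phosphanylidene)acetamide | CON(C)C(=O)C=P(c1ccccc1)(c1ccccc1)c1ccccc1 | starting material
11 | (2E)-N-methoxy-N,3-dimethyl-4-oxopent-2-enamide | CON(C)C(=O)/C=C(C)/C(C)=O | intermediate
12 | (2E)-4-[(tert-butyldimethylsilyl)oxy]-N-methoxy-N,3-dimethylpenta-2,4-dienamide | CON(C)C(=O)/C=C(C)/C(O[Si](C)(C)C(C)(C)C)=C | intermediate
13 | (Z)-alkenyllithium from 8 (lithium in place of iodine) | CC(C)/C(O[Si](C)(C)C(C)(C)C)=C/[C@@H](O[Si](C)(C)C(C)(C)C)/C=C(C)\[Li] | intermediate
14 | (3Z,5S,6Z,9E)-3,5,11-tris[(tert-butyldimethylsilyl)oxy]-2,7,10-trimethyldodeca-3,6,9,11-tetraen-8-one | CC(C)/C(O[Si](C)(C)C(C)(C)C)=C/[C@@H](O[Si](C)(C)C(C)(C)C)/C=C(C)\C(=O)/C=C(C)/C(O[Si](C)(C)C(C)(C)C)=C | intermediate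
15 | tris-silyl bicyclic ketone (C6=C7(OTBS) dienol ether, C8 ketone, 3α-OTBS, 10β-OTBS; configuration as in 20) | CC1=C[C@H](O[Si](C)(C)C(C)(C)C)[C@@H]2[C@@](C)(C=C1O[Si](C)(C)C(C)(C)C)C(=O)C[C@@]2(O[Si](C)(C)C(C)(C)C)C(C)C | intermediate
16 | 8β-alcohol of 15 (tris-silyl cyclopentanol) | CC1=C[C@H](O[Si](C)(C)C(C)(C)C)[C@@H]2[C@@](C)(C=C1O[Si](C)(C)C(C)(C)C)[C@H](O)C[C@@]2(O[Si](C)(C)C(C)(C)C)C(C)C | intermediate
17 | diol enone (3α-OH, 8β-OH, 10β-OTBS, C7 ketone) | CC1=C[C@H](O)[C@@H]2[C@@](C)(CC1=O)[C@H](O)C[C@@]2(O[Si](C)(C)C(C)(C)C)C(C)C | intermediate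
18 | 4-[(tert-butyldimethylsilyl)oxy]benzoic acid | O=C(O)c1ccc(O[Si](C)(C)C(C)(C)C)cc1 | starting material
19 | 3α-{4-[(tert-butyldimethylsilyl)oxy]benzoyloxy} ester (8β-OH, 10β-OTBS) | CC1=C[C@H](OC(=O)c2ccc(O[Si](C)(C)C(C)(C)C)cc2)[C@@H]2[C@@](C)(CC1=O)[C@H](O)C[C@@]2(O[Si](C)(C)C(C)(C)C)C(C)C | intermediate
20 | CNP0199397.1 | CC1=C[C@H](OC(=O)c2ccc(O)cc2)[C@@H]2[C@@](C)(CC1=O)[C@H](O)C[C@@]2(O)C(C)C | target

Total step count: 11. Longest linear sequence: 9 steps (steps 1–4 and 7–11).

Steps most likely to fail

1. Step 8 (proposed new method). The enol silane may add 1,2 to the dienone carbonyl (five-membered ring) instead of 1,4; the oxocarbenium ion may lose its silyl group before C9 closes; the doubly allylic C3 silyl ether may ionise; or the ring fusion may form without trans control. The fallback makes the two bonds in separate, known operations. It sets out from 14 and comes back at 17. A stoichiometric TiCl4-mediated intramolecular Mukaiyama–Michael addition (CH2Cl2, −78 °C, aqueous work-up) would give the cycloheptenone triketone F1, whose C4 centre α to the isobutyryl group can be equilibrated with DBU. Regioselective enolisation of the methyl ketone with (c-Hex)2BCl/Et3N and intramolecular aldol addition to the isopropyl ketone would give the hydroxy diketone F2. Silylation of the tertiary alcohol (TBSOTf, 2,6-lutidine) would give the silyl ether F3. Reduction of the saturated ketone in the presence of the enone (NaBH4, MeOH/CH2Cl2, −78 °C) would give the alcohol F4, and HF·pyridine would then give 17.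

2. Step 10. The acylation may not discriminate between the two secondary hydroxyl groups (reaction at C8–OH or double acylation). The fallback changes the order of events so that only one hydroxyl is present at the acylation. It sets out from 15 and comes back at 19. HF·pyridine on 15 without prior reduction would give the keto enone alcohol F5. Steglich esterification with 18 would give the keto ester F6. Selective reduction of the saturated C8 ketone in the presence of the enone (NaBH4, MeOH/CH2Cl2, −78 °C, hydride from the α-face) would give 19.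

3. Step 3. Facial control by the chiral boron enolate of a methyl ketone may be insufficient, and the (Z)-iodo enal may isomerise during the reaction. The fallback replaces the stoichiometric boron reagent by a catalytic Mukaiyama aldol reaction. It sets out from 5 and comes back at 7. The kinetic enol silane 2-(trimethylsilyloxy)-3-methylbut-1-ene F7 (LDA, Me3SiCl, THF, −78 °C) would be added to 4 under chiral Lewis-base catalysis (SiCl4, chiral bisphosphoramide, iPr2NEt, CH2Cl2, −78 °C).

Further compounds
F1 | step 8 | cycloheptenone triketone (3α-OTBS, 4-isobutyryl, 5-acetyl, 5-methyl) | CC1=C[C@H](O[Si](C)(C)C(C)(C)C)[C@@H](C(=O)C(C)C)[C@@](C)(CC1=O)C(C)=O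
F2 | step 8 | bicyclic hydroxy diketone (3α-OTBS, 10β-OH, C7 and C8 ketones) | CC1=C[C@H](O[Si](C)(C)C(C)(C)C)[C@@H]2[C@@](C)(CC1=O)C(=O)C[C@@]2(O)C(C)C
F3 | step 8 | bis-silyl bicyclic diketone (3α-OTBS, 10β-OTBS) | CC1=C[C@H](O[Si](C)(C)C(C)(C)C)[C@@H]2[C@@](C)(CC1=O)C(=O)C[C@@]2(O[Si](C)(C)C(C)(C)C)C(C)C
F4 | step 8 | bis-silyl enone alcohol (3α-OTBS, 8β-OH, 10β-OTBS) | CC1=C[C@H](O[Si](C)(C)C(C)(C)C)[C@@H]2[C@@](C)(CC1=O)[C@H](O)C[C@@]2(O[Si](C)(C)C(C)(C)C)C(C)C
F5 | step 10 | keto enone alcohol (3α-OH, C8 ketone, 10β-OTBS) | CC1=C[C@H](O)[C@@H]2[C@@](C)(CC1=O)C(=O)C[C@@]2(O[Si](C)(C)C(C)(C)C)C(C)C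
F6 | step 10 | keto ester (3α-aroyloxy with aryl OTBS, C8 ketone, 10β-OTBS) | CC1=C[C@H](OC(=O)c2ccc(O[Si](C)(C)C(C)(C)C)cc2)[C@@H]2[C@@](C)(CC1=O)C(=O)C[C@@]2(O[Si](C)(C)C(C)(C)C)C(C)C
F7 | step 3 | 2-(trimethylsilyloxy)-3-methylbut-1-ene | CC(C)C(=C)O[Si](C)(C)C
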